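**Plan**
1. The target is the 4‑hydroxy‑5‑methylcoumarin ether of an oxidised C10 chain, numbered here C1' (OCH2) to C8' (=CH2), with methyl groups on C3' and C7'.
2. Retrosynthetic cuts, in order: (a) C6'–OOH with the C7'=C8' methylidene back to the C6'=C7' prenyl alkene (ene retron); (b) the C4'–C5' bond of the resulting homoallylic alcohol, giving the E‑enal (C4' aldehyde on C3'(Me)=C2') and a 1,1‑dimethylallyl donor; (c) the C4' aldehyde back to the E‑methyl group of a prenyl ether; (d) the C1'–O ether bond; (e) the pyranone ring.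
3. Enabling feature: the carbinol C4' sits one CH2 (C5') away from the alkene carbon C6', which is the product pattern of an allyl transfer. In its 2‑oxonia‑Cope form this transfer moves the C2 configuration of a camphor‑derived tertiary alcohol into C4' and delivers the prenyl unit in linear form.
4. Forward order: the pyranone ring is closed on the benzene ring first, then O‑prenylation, two‑stage allylic oxidation to the enal, joining of the chain at C4'–C5', and photo‑oxygenation last.
5. Stereochemistry: C2'=C3' (E) from the E‑selective SeO2 oxidation; C4' (S) from camphor by chirality transfer; C6' (S) is created in the final ene reaction, which is not expected to be face‑selective, and is secured by separation of the C6' epimers.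

Key step: step 6

In step 6 whichever donor enantiomer delivers the drawn alcohol is taken; either is made in the same way from camphor.

**Step 1**
Reactants: 1 1‑(2‑hydroxy‑6‑methylphenyl)ethan‑1‑one; 2 diethyl carbonate
Product: 4 4‑hydroxy‑5‑methyl‑2H‑chromen‑2‑one, via β‑keto ester 3 (not isolated)
Conditions: NaH, toluene, 110 °C; then aq. HCl
Reagents that add atoms: none
Why: Claisen condensation of the ketone enolate with diethyl carbonate gives the β‑keto ester, whose ester group is attacked by the ortho phenoxide to close the pyranone ring, the standard synthesis of 4‑hydroxycoumarins from 2‑hydroxyacetophenones.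

**Step 2**
Reactants: 4 4‑hydroxy‑5‑methyl‑2H‑chromen‑2‑one; 5 1‑bromo‑3‑methylbut‑2‑ene
Product: 6 5‑methyl‑4‑[(3‑methylbut‑2‑en‑1‑yl)oxy]‑2H‑chromen‑2‑one
Conditions: K2CO3, acetone, 56 °C
Reagents that add atoms: none
Why: Williamson‑type O‑alkylation of the 4‑hydroxycoumarin anion with an allylic bromide is the usual preparation of 4‑allyloxycoumarins; C3‑alkylated material is removed by chromatography and the temperature stays well below that of a Claisen rearrangement of the ether.

**Step 3**
Reactants: 6 5‑methyl‑4‑[(3‑methylbut‑2‑en‑1‑yl)oxy]‑2H‑chromen‑2‑one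
Product: 7 4‑{[(2E)‑4‑hydroxy‑3‑methylbut‑2‑en‑1‑yl]oxy}‑5‑methyl‑2H‑chromen‑2‑one
Conditions: SeO2 (cat.), t‑BuOOH, CH2Cl2, 0 °C to rt
Reagents that add atoms: tert‑butyl hydroperoxide, CC(C)(C)OO; selenium dioxide, O=[Se]=O (catalytic carrier of the oxygen atom)
Why: Riley allylic oxidation in its catalytic form (ene reaction at the more substituted alkene carbon, then [2,3]‑sigmatropic shift) oxidises only the methyl group trans to the chain, which fixes the E geometry of C2'=C3'; any enal formed by over‑oxidation is the product of step 4 and is carried along.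

**Step 4**
Reactants: 7 4‑{[(2E)‑4‑hydroxy‑3‑methylbut‑2‑en‑1‑yl]oxy}‑5‑methyl‑2H‑chromen‑2‑one
Product: 8 (2E)‑2‑methyl‑4‑[(5‑methyl‑2‑oxo‑2H‑chromen‑4‑yl)oxy]but‑2‑enal
Conditions: Dess–Martin periodinane, CH2Cl2, 0 °C to rt
Reagents that add atoms: none
Why: Dess–Martin oxidation of a primary allylic alcohol gives the enal under neutral conditions without E/Z isomerisation or cleavage of the vinylogous‑carbonate ether.

**Step 5**
Reactants: 9 1,7,7‑trimethylbicyclo[2.2.1]heptan‑2‑one (camphor of the required handedness); 10 (3‑methylbut‑2‑en‑1‑yl)magnesium chloride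
Product: 11 1,7,7‑trimethyl‑2‑(2‑methylbut‑3‑en‑2‑yl)bicyclo[2.2.1]heptan‑2‑ol (exo OH)
Conditions: THF, −20 °C to 0 °C; aq. NH4Cl
Reagents that add atoms: none
Why: In this Grignard addition the allylic reagent reacts through its γ‑carbon (six‑membered SE2' transition state) and approaches the carbonyl from the endo face because the syn C7 methyl blocks the exo face, so the new C2 stereocenter (exo OH, endo 1,1‑dimethylallyl) is set by the camphor skeleton.

**Step 6**
Reactants: 8 (2E)‑2‑methyl‑4‑[(5‑methyl‑2‑oxo‑2H‑chromen‑4‑yl)oxy]but‑2‑enal; 11 1,7,7‑trimethyl‑2‑(2‑methylbut‑3‑en‑2‑yl)bicyclo[2.2.1]heptan‑2‑ol (exo OH; enantiomer that gives 4'S)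
Product: 14 4‑{[(2E,4S)‑4‑hydroxy‑3,7‑dimethylocta‑2,6‑dien‑1‑yl]oxy}‑5‑methyl‑2H‑chromen‑2‑one, via oxocarbenium ion 12 (not isolated), via rearranged oxocarbenium ion 13 (not isolated)
Conditions: camphor‑10‑sulfonic acid (20 mol %), CH2Cl2, 25 °C
Reagents that add atoms: none
Why: Acid‑catalysed condensation of the tertiary alcohol 11 with the aldehyde 8 gives the (E)‑oxocarbenium ion 12, which undergoes a chair‑like [3,3]‑sigmatropic (2‑oxonia‑Cope) rearrangement in which the CH2 terminus of the 1,1‑dimethylallyl group bonds to C4' while the C2(camphor)–CMe2 bond breaks; the resulting ion 13 is hydrolysed by the water released in the condensation to 14 and camphor, so the C4' oxygen comes from the donor. The closest known reaction type is the acid‑catalysed allyl and prenyl transfer from camphor‑ or menthone‑derived branched homoallylic alcohols to aldehydes. No ring is closed; the six‑membered array exists only in the transition state. The new stereocenter C4' is controlled by the C2 stereocenter of the donor, which is consumed: the C1 bridgehead with its methyl forces the oxocarbenium carbon to lie syn to C3H2, the aldehyde substituent is equatorial (E‑oxocarbenium), and the allyl unit held on the endo face then reaches, in the chosen enantiomer, only the Si face of C4', which corresponds to 4'S. The step needs linear regiochemistry, which the [3,3] transposition enforces (bond formation at the CH2 terminus, new trisubstituted C6'=C7' alkene), and chemoselectivity for the aldehyde, which should hold because the coumarin lactone, its enol ether and the C2'=C3' alkene are inert to catalytic sulfonic acid. The transfer is driven by relief of strain between the two adjacent quaternary carbons of 11, by the more substituted alkene and by release of the ketone.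

**Step 7**
Reactants: 14 4‑{[(2E,4S)‑4‑hydroxy‑3,7‑dimethylocta‑2,6‑dien‑1‑yl]oxy}‑5‑methyl‑2H‑chromen‑2‑one
Product: 15 4‑{[(2E,4S,6S)‑6‑hydroperoxy‑4‑hydroxy‑3,7‑dimethylocta‑2,7‑dien‑1‑yl]oxy}‑5‑methyl‑2H‑chromen‑2‑one
Conditions: O2, tetraphenylporphyrin (cat.), visible light, CH2Cl2, −20 °C; preparative HPLC
Reagents that add atoms: dioxygen, O=O
Why: In this Schenck ene reaction singlet oxygen should attack only the electron‑rich C6'=C7' alkene (C2'=C3' is deactivated by two allylic oxygens, the coumarin enol ether is electron‑poor) and hydrogen transfer from a C7' methyl group gives the secondary hydroperoxide with the C7'=C8' methylidene; C6' is created here without reliable bias from the remote C4' carbinol, so the (6'S) epimer is secured by HPLC separation from the (6'R) epimer and from the tertiary C7' hydroperoxide regioisomer.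

**Compound list**
1 | 1‑(2‑hydroxy‑6‑methylphenyl)ethan‑1‑one | CC(=O)c1c(C)cccc1O | starting material
2 | diethyl carbonate | CCOC(=O)OCC | starting material
3 | ethyl 3‑(2‑hydroxy‑6‑methylphenyl)‑3‑oxopropanoate (β‑keto ester) | CCOC(=O)CC(=O)c1c(C)cccc1O | intermediate
4 | 4‑hydroxy‑5‑methyl‑2H‑chromen‑2‑one | Cc1cccc2oc(=O)cc(O)c12 | intermediate
5 | 1‑bromo‑3‑methylbut‑2‑ene | CC(C)=CCBr | starting material
6 | 5‑methyl‑4‑[(3‑methylbut‑2‑en‑1‑yl)oxy]‑2H‑chromen‑2‑one | CC(C)=CCOc1cc(=O)oc2cccc(C)c12 | intermediate
7 | 4‑{[(2E)‑4‑hydroxy‑3‑methylbut‑2‑en‑1‑yl]oxy}‑5‑methyl‑2H‑chromen‑2‑one | OC/C(C)=C/COc1cc(=O)oc2cccc(C)c12 | intermediate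
8 | (2E)‑2‑methyl‑4‑[(5‑methyl‑2‑oxo‑2H‑chromen‑4‑yl)oxy]but‑2‑enal | O=C/C(C)=C/COc1cc(=O)oc2cccc(C)c12 | intermediate
9 | 1,7,7‑trimethylbicyclo[2.2.1]heptan‑2‑one, camphor (one enantiomer; its configuration is not encoded in the SMILES of 9 and 11–13) | CC1(C)C2CCC1(C)C(=O)C2 | starting material
10 | (3‑methylbut‑2‑en‑1‑yl)magnesium chloride | CC(C)=CC[Mg]Cl | starting material
11 | 1,7,7‑trimethyl‑2‑(2‑methylbut‑3‑en‑2‑yl)bicyclo[2.2.1]heptan‑2‑ol (exo OH) | CC1(C)C2CCC1(C)C(O)(C(C)(C)C=C)C2 | intermediate
12 | (E)‑oxocarbenium ion from 11 and 8 (donor oxygen bound to C4' as O+=C4'H) | CC1(C)C2CCC1(C)C(/[O+]=C/C(C)=C/COc1cc(=O)oc3cccc(C)c13)(C(C)(C)C=C)C2 | intermediate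
13 | rearranged oxocarbenium ion (camphor C2=O+ bound to (S)‑C4', prenyl on C4') | CC1(C)C2CCC1(C)C(=[O+][C@@H](CC=C(C)C)/C(C)=C/COc1cc(=O)oc3cccc(C)c13)C2 | intermediate
14 | 4‑{[(2E,4S)‑4‑hydroxy‑3,7‑dimethylocta‑2,6‑dien‑1‑yl]oxy}‑5‑methyl‑2H‑chromen‑2‑one | CC(C)=CC[C@H](O)/C(C)=C/COc1cc(=O)oc2cccc(C)c12 | intermediate
15 | 4‑{[(2E,4S,6S)‑6‑hydroperoxy‑4‑hydroxy‑3,7‑dimethylocta‑2,7‑dien‑1‑yl]oxy}‑5‑methyl‑2H‑chromen‑2‑one | C=C(C)[C@H](C[C@H](O)/C(C)=C/COc1cc(=O)oc2cccc(C)c12)OO | target

**Count**
Total steps: 7. Longest linear sequence: 6 steps (steps 1, 2, 3, 4, 6, 7); step 5 is a one‑step branch.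

**Steps most likely to fail**

Step 7. The ene reaction has no element that discriminates the two faces of C6'=C7', and hydrogen abstraction from C5' competes with abstraction from the methyl group. The (6'S) hydroperoxide is therefore formed together with its C6' epimer and the tertiary regioisomer, and direct separation of the labile free hydroperoxides may be impractical. The fallback sets out from 14 and comes back at 15. The crude photo‑oxygenation mixture is treated with 2‑methoxypropene and catalytic pyridinium p‑toluenesulfonate (CH2Cl2, 0 °C). This converts the hydroperoxide into its 2‑methoxyprop‑2‑yl peroxyketal and the C4' hydroxyl into the mixed ketal. The doubly protected (6'S) compound, 4‑{[(2E,4S,6S)‑4‑[(2‑methoxypropan‑2‑yl)oxy]‑6‑[(2‑methoxypropan‑2‑yl)peroxy]‑3,7‑dimethylocta‑2,7‑dien‑1‑yl]oxy}‑5‑methyl‑2H‑chromen‑2‑one F1, should be stable on silica and is separated there from its isomers. Aqueous acetic acid in THF then releases 15. The relative configuration is checked on an aliquot by reduction to the 1,3‑diol and 13C analysis of its acetonide. This fallback secures isolation and assignment; it does not add facial control.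

Step 6. Condensation of the hindered tertiary alcohol with a conjugated, α‑branched aldehyde may be slow, and acid‑promoted ionisation at the doubly allylic C4'–O bond or capture of the prenyl alkene by an oxocarbenium ion may erode enantiopurity or consume material. The fallback sets out from 8 and comes back at 14. α‑Selective 1,2‑addition of a prenylbarium reagent (from prenyl chloride and activated barium, THF, −78 °C) gives the racemic alcohol rac‑4‑{[(2E)‑4‑hydroxy‑3,7‑dimethylocta‑2,6‑dien‑1‑yl]oxy}‑5‑methyl‑2H‑chromen‑2‑one F2. Dess–Martin oxidation gives the enone 4‑{[(2E)‑3,7‑dimethyl‑4‑oxoocta‑2,6‑dien‑1‑yl]oxy}‑5‑methyl‑2H‑chromen‑2‑one F3. Corey–Bakshi–Shibata reduction with the (R)‑methyl oxazaborolidine and catecholborane (toluene, −78 °C), with the α‑methyl alkenyl group as the large substituent, should then deliver the (S)‑alcohol 14 under catalyst control.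

Step 2. The ambident 4‑hydroxycoumarin anion may be alkylated at C3 (and then a second time) instead of at oxygen. The fallback sets out from 4 and comes back at 6, and reverses the polarity of the ether formation. Compound 4 is converted with POCl3 into 4‑chloro‑5‑methyl‑2H‑chromen‑2‑one F4. Sodium 3‑methylbut‑2‑en‑1‑olate (3‑methylbut‑2‑en‑1‑ol, NaH, THF, 0 °C) then displaces chloride by addition–elimination at C4, which can only give the O‑linked ether 6.

**Further compounds**
F1 | step 7 | 4‑{[(2E,4S,6S)‑4‑[(2‑methoxypropan‑2‑yl)oxy]‑6‑[(2‑methoxypropan‑2‑yl)peroxy]‑3,7‑dimethylocta‑2,7‑dien‑1‑yl]oxy}‑5‑methyl‑2H‑chromen‑2‑one | C=C(C)[C@H](C[C@H](OC(C)(C)OC)/C(C)=C/COc1cc(=O)oc2cccc(C)c12)OOC(C)(C)OC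
F2 | step 6 | rac‑4‑{[(2E)‑4‑hydroxy‑3,7‑dimethylocta‑2,6‑dien‑1‑yl]oxy}‑5‑methyl‑2H‑chromen‑2‑one | CC(C)=CCC(O)/C(C)=C/COc1cc(=O)oc2cccc(C)c12
F3 | step 6 | 4‑{[(2E)‑3,7‑dimethyl‑4‑oxoocta‑2,6‑dien‑1‑yl]oxy}‑5‑methyl‑2H‑chromen‑2‑one | CC(C)=CCC(=O)/C(C)=C/COc1cc(=O)oc2cccc(C)c12
F4 | step 2 | 4‑chloro‑5‑methyl‑2H‑chromen‑2‑one | Cc1cccc2oc(=O)cc(Cl)c12
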